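The constants stand for no real mixture; no experiment stands behind them.

Amounts first: the three flasks hold the same charges, with 0.37 mM of impurity set against 1.9 mM of racemization catalyst, and they differ in temperature.

    racemization catalyst + impurity → spent catalyst (k1 = 58 /M/s, Ea1 = 45.0 kJ/mol)
    partner + free catalyst + left-handed substrate → free catalyst + left-handed product (k2 = 0.13 /M²/s, Ea2 = 43.0 kJ/mol)
    left-handed substrate + racemization catalyst ⇌ right-handed substrate + racemization catalyst, rate k3*[racemization catalyst]*[left-handed substrate] forward; the back reaction follows from the equilibrium constant (k3 = 2.4 /M/s, Ea3 = 48.0 kJ/mol)
    partner + free catalyst + right-handed substrate → free catalyst + right-handed product (k4 = 0.0098 /M²/s, Ea4 = 64.0 kJ/mol)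
    (constants at 25 °C)

| setting | Monday's | Tuesday's | Thursday's |
|---|---|---|---|
| left-handed substrate | 0.95 M | 0.95 M | 0.95 M |
| partner | 2.09 M | 2.09 M | 2.09 M |
| free catalyst | 4.8 mM | 4.8 mM | 4.8 mM |
| racemization catalyst | 1.9 mM | 1.9 mM | 1.9 mM |
| impurity | 0.37 mM | 0.37 mM | 0.37 mM |
| right-handed substrate | 0.95 M | 0.95 M | 0.95 M |
| temperature | 75 °C | 50 °C | 25 °C |
| time | 25 min | 25 min | 25 min |

- free catalyst is single-handed; left-handed substrate and right-handed substrate are mirror images of each other, charged as a racemate, each of them at the stated concentration
- the list of constants is for 25 °C, to be carried to other temperatures by the activation energies

1. the flask with the highest share of left-handed product in all that became left-handed product or right-handed product ("all alike" if they lie within 1.5 percentage points) (Monday's / Tuesday's / Thursday's / all alike)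
2. share of left-handed product in all that became left-handed product or right-handed product, Monday's
3. share of left-handed product in all that became left-handed product or right-handed product, Tuesday's
4. share of left-handed product in all that became left-handed product or right-handed product, Thursday's

If the two substrate forms stayed equal, the share of left-handed product would be the selectivity factor divided by that factor plus one. The factor here is the constant of the left-handed step over that of the right-handed step, at the flask's temperature. It is 13.3 at 25 °C, 6.89 at 50 °C and 3.93 at 75 °C. The first answer therefore reads 93.0% for Thursday's, 87.3% for Tuesday's and 79.7% for Monday's.

That answer needs racemization to keep up. In Thursday's flask the impurity takes 0.37 mM of the racemization catalyst on a time of 9.07 s, far shorter than the run, so 1.53 mM remains at work, and the reckoning takes the same amount for Tuesday's and Monday's. At Thursday's start that amount turns substrate over at 0.00367 /s, while left-handed substrate is consumed at 0.00130 /s. Racemization is faster, but only by a factor of 2.82, so a small gap between the forms is to be expected.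

So the first answer goes back in. The forms fall together when racemization carries half the difference of the two consumption rates. Right-handed substrate then exceeds left-handed by that half-difference over the racemization rate. For Thursday's, with partner at its charge, this is 0.164; call this fractional excess of right-handed over left-handed substrate the lag. The share becomes the factor over the factor plus one plus the lag. Monday's lag is 0.0991 and Tuesday's 0.130, which commits Thursday's to 92.0% and Monday's to 78.1%.

The weak link is the partner, held so far at its charge. The lag scales with partner, and partner goes one for one with substrate, falling over a complete run from 2.09 M to 0.190 M. Its mean is 1.14 M, a fraction 0.545 of the charge. Scaling the lags by that fraction gives 78.8% for Monday's, 86.5% for Tuesday's and 92.4% for Thursday's, the highest. That mean belongs to a complete run, but Thursday's substrate falls at the start on a time of 23.8 min, close to the 25 min of the run, so Thursday's flask stops short of complete, its partner stays above that mean, and its figure stands a little high.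

The forecast stood slightly lower, at 78.6%, 86.2% and 92.1% with Thursday's highest, holding that “the slight depletion of the left-handed substrate trims each share by only about a point”.

The simulation gives 78.9% for Monday's, 86.5% for Tuesday's and 92.3% for Thursday's, so Thursday's is highest. At 25.0 min Thursday's flask keeps 47% of its left-handed substrate and 51% of its right-handed, with 53% of its partner left. For the repeat of Monday's at 100 °C, the factor is 2.42 and the scaled lag 0.0379, giving 70.0%, and that flask gives 70.0%.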